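The carbocycle of the target (C4a, C5, C6, C7, C8, C8a in isochromene numbering, used throughout) is cut at C7–C8 and C4a–C8a into a 3-ethoxy-2-methylfuran and an (E)-3-aroyloxyacrolein. The feature exploited is the C7 methyl carbinol that sits para to C4a in this ring with the C8 ester oxygen cis to its own oxygen: the furan oxygen is the future C7 hydroxyl. One enantioselective Diels–Alder reaction closes the ring, forms both bonds, sets C7 and C8 and places the orsellinate on C8. Its precursors are furan 8, which carries a masked propynal at its C5 for the later pyran, and MOM-protected enal ester 16.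

Key step: step 9

Remark on the chemistry: the catalyst antipode in step 9 is chosen on the assumption that enal 16 reacts as its s-trans rotamer, bound to boron anti to the vinyl group with the formyl C–H···O contact to the catalyst ring oxygen; in that assembly the (R)-oxazaborolidinium leaves the α-Si face open, which leads to (7R,8R).

Step 1
Reactants: 1 3,3-diethoxyprop-1-yne; 2 acetaldehyde
Product: 4 5,5-diethoxypent-3-yn-2-ol (racemic), via lithium acetylide 3 (not isolated)
Conditions: n-BuLi, THF, −78 °C; then 2, −78 to 0 °C; H2O quench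
Reagents that add atoms: none
Why: Addition of a lithium acetylide to an aldehyde (alkynylation) tolerates the base-stable acetal; the carbinol centre forms as the racemate, which is acceptable because it becomes sp2 in step 2.

Step 2
Reactants: 4 5,5-diethoxypent-3-yn-2-ol
Product: 5 3-ethoxy-2-methylfuran
Conditions: Ph3PAuNTf2 (2 mol %), EtOH, rt
Reagents that add atoms: ethanol, CCO
Why: Gold-catalysed alkoxylation–cyclodehydration of an acetal-bearing propargylic alcohol: ethanol adds to the activated alkyne at the carbon remote from the electron-withdrawing acetal, the carbinol oxygen closes on the acetal carbon and loss of two ethanol molecules aromatises the ring to the 2-substituted 3-alkoxyfuran, which is volatile and is carried on as a concentrated solution.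

Step 3
Reactants: 5 3-ethoxy-2-methylfuran
Product: 7 3-ethoxy-5-iodo-2-methylfuran, via 5-lithiofuran 6 (not isolated)
Conditions: n-BuLi, THF, −78 to 0 °C; then I2, −78 °C; used without storage
Reagents that add atoms: iodine, [I][I]
Why: α-Lithiation of a furan followed by iodinolysis: C5 carries the only free α-hydrogen, which is far more acidic than H-4 or the methyl hydrogens, so iodine should enter at C5 alone.

Step 4
Reactants: 7 3-ethoxy-5-iodo-2-methylfuran; 1 3,3-diethoxyprop-1-yne
Product: 8 5-(3,3-diethoxyprop-1-yn-1-yl)-3-ethoxy-2-methylfuran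
Conditions: Pd(PPh3)2Cl2 (2 mol %), CuI (4 mol %), Et3N, THF, rt, degassed
Reagents that add atoms: none
Why: Sonogashira coupling of a heteroaryl iodide with a terminal alkyne runs at room temperature under amine base, which leaves the acetal and the alkoxyfuran untouched.

Step 5
Reactants: 9 orsellinic acid
Product: 10 methoxymethyl 2,4-bis(methoxymethoxy)-6-methylbenzoate
Conditions: NaH, MOMCl, DMF, 0 °C to rt
Reagents that add atoms: chloromethyl methyl ether, COCCl
Why: Williamson-type O-alkylation of the carboxylate and both phenoxides (the hydrogen-bonded 2-OH needs the hydride base) masks every acidic hydrogen in one operation.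

Step 6
Reactants: 10 methoxymethyl 2,4-bis(methoxymethoxy)-6-methylbenzoate
Product: 11 2,4-bis(methoxymethoxy)-6-methylbenzoic acid
Conditions: KOH, MeOH/H2O, 60 °C; then 1 M HCl to pH 4, 0 °C
Reagents that add atoms: potassium hydroxide, [K+].[OH-]
Why: Saponification of the acyloxymethyl ester, whose hemiacetal leaving group makes it labile even between two ortho substituents, while aryl MOM ethers are inert to hydroxide and survive the brief cold acidification.

Step 7
Reactants: 12 1,1,3,3-tetramethoxypropane
Product: 14 sodium (E)-3-oxoprop-1-en-1-olate, via malondialdehyde 13 (not isolated)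
Conditions: cat. aq HCl, H2O, 40 °C; then NaOH (1 equiv), 0 °C; evaporate, triturate with acetone
Reagents that add atoms: water, O; sodium hydroxide, [Na+].[OH-]
Why: Acid-catalysed acetal hydrolysis followed by deprotonation of the vinylogous acid gives the sodium enolate, which adopts the extended (E) geometry needed in the dienophile.

Step 8
Reactants: 11 2,4-bis(methoxymethoxy)-6-methylbenzoic acid; 14 sodium (E)-3-oxoprop-1-en-1-olate
Product: 16 (E)-3-oxoprop-1-en-1-yl 2,4-bis(methoxymethoxy)-6-methylbenzoate, via aroyl chloride 15 (not isolated)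
Conditions: 1-chloro-N,N,2-trimethylprop-1-en-1-amine, CH2Cl2, 0 °C; then 14, 15-crown-5 (10 mol %), MeCN, 0 °C to rt
Reagents that add atoms: none
Why: The α-chloroenamine makes the acid chloride without releasing HCl, so the MOM ethers survive, and O-acylation of the malondialdehyde enolate (esterification of a vinylogous carboxylate) carries the (E) geometry of the enolate into the enol ester.

Step 9
Reactants: 8 5-(3,3-diethoxyprop-1-yn-1-yl)-3-ethoxy-2-methylfuran; 16 (E)-3-oxoprop-1-en-1-yl 2,4-bis(methoxymethoxy)-6-methylbenzoate
Product: 17 (1R,2R,3R,4R)-4-(3,3-diethoxyprop-1-yn-1-yl)-6-ethoxy-3-formyl-1-methyl-7-oxabicyclo[2.2.1]hept-5-en-2-yl 2,4-bis(methoxymethoxy)-6-methylbenzoate (aldehyde endo, ester exo)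
Conditions: (R)-3,3-diphenyl-1-(2-methylphenyl)tetrahydro-1H,3H-pyrrolo[1,2-c][1,3,2]oxazaborole (20 mol %), HN(SO2CF3)2 (17 mol %), CH2Cl2, −78 °C; Et3N quench at −78 °C; Et3N-deactivated silica
Reagents that add atoms: none
Why: This is a normal-demand, concerted but asynchronous Diels–Alder reaction between the electron-rich furan and the boron-bound enal, in which the ethoxy group makes furan C2 the most nucleophilic terminus, so the C7–C8 bond to the enal β-carbon leads and the C4a–C8a bond to the α-carbon follows, placing the ethoxy-bearing C6 para to the formyl-bearing C8a. The closest known reactions are the cycloadditions of 3-alkoxyfurans with activated alkenes and the oxazaborolidinium-catalysed enantioselective Diels–Alder reactions of furans and of enals. The carbocycle (C4a, C5, C6, C7, C8, C8a) is closed by intermolecular suprafacial [4+2] addition across furan C2 and C5, which leaves the furan oxygen as the one-atom bridge between C7 and C4a. The bridgehead centres C7 and C4a follow from that suprafacial addition, the trans relation of C8 and C8a is inherited from the (E)-alkene, the endo position of the Lewis-acid-bound formyl group puts the aroyloxy group exo and so syn to the bridging oxygen, and the absolute sense comes from the catalyst, whose phenyl group cis to the bound aldehyde covers one face of the s-trans enal so that the furan adds to the open α-Si face. The step needs para regiochemistry, an endo aldehyde and one enal face, which are secured by the ethoxy donor, by the endo preference of the activated aldehyde at −78 °C and by the aldehyde-bound chiral cation; the acid is kept below the amount of oxazaborolidine so that no free HN(SO2CF3)2 can attack the furan, the acetal or the MOM ethers.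

Step 10
Reactants: 17 cycloadduct
Product: 18 (1R,6R)-3-(3,3-diethoxyprop-1-yn-1-yl)-5-ethoxy-2-formyl-6-hydroxy-6-methylcyclohexa-2,4-dien-1-yl 2,4-bis(methoxymethoxy)-6-methylbenzoate
Conditions: DBU (1.2 equiv), CH2Cl2, −40 to 0 °C
Reagents that add atoms: none
Why: Base-induced β-elimination (E1cB) opening of a 7-oxanorbornene: removal of H-8a next to the aldehyde expels the bridging oxygen from C4a, a bond weakened by ring strain and by the ethoxy group (vinylogous ketal), to give the push–pull dienal and the C7 tertiary alcohol; C7 and C8 are not involved and keep their configuration, while C4a and C8a become sp2.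

Step 11
Reactants: 18 dienal
Product: 19 (7R,8R)-3-(diethoxymethyl)-7-hydroxy-7-methyl-6-oxo-7,8-dihydro-6H-isochromen-8-yl 2,4-bis(methoxymethoxy)-6-methylbenzoate
Conditions: AuCl3 (5 mol %), H2O (5 equiv), MeCN, 0 °C to rt
Reagents that add atoms: water, O
Why: Gold-catalysed 6-endo-dig cycloisomerisation of an enynal: the carbonyl oxygen adds to the activated alkyne carbon C3 to give a pyrylium-type cation stabilised by the C6 ethoxy group, protodeauration gives C4–H, and water adds at C6 with loss of ethanol to reveal the ketone; the acetal is kept through this step because a free ynal would direct the oxygen to C4.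

Step 12
Reactants: 19 pyran acetal
Product: 20 (7R,8R)-3-formyl-7-hydroxy-7-methyl-6-oxo-7,8-dihydro-6H-isochromen-8-yl 2,4-dihydroxy-6-methylbenzoate
Conditions: TFA/H2O/CH2Cl2 (4:1:4), 0 °C to rt
Reagents that add atoms: water, O
Why: Aqueous acid hydrolysis removes the acetal (slow to ionise beside the electron-poor pyranone, hence the strong acid) and both aryl MOM ethers in one operation, while the vinylogous ester core and the hindered C8 ester should withstand acid at this temperature.

Step 13
Reactants: 20 aldehyde; 21 tert-butyl 2-(triphenyl-λ5-phosphanylidene)acetate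
Product: 22 tert-butyl (E)-3-[(7R,8R)-8-(2,4-dihydroxy-6-methylbenzoyl)oxy-7-hydroxy-7-methyl-6-oxo-7,8-dihydro-6H-isochromen-3-yl]prop-2-enoate
Conditions: 21 (1.2 equiv), CH2Cl2, rt
Reagents that add atoms: none
Why: Wittig olefination with a stabilised ylide is (E)-selective and needs no added base, so the acyloxy ketol and the electrophilic C1 of the pyran are not exposed to base, and the weakly basic ylide does not disturb the free phenols.

Step 14
Reactants: 22 tert-butyl ester
Product: 23 target
Conditions: TFA/CH2Cl2 (1:3), 0 °C to rt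
Reagents that add atoms: none
Why: Acidolysis of the tert-butyl ester, with loss of the tert-butyl cation as isobutene, frees the acid without base or nucleophile, and neither the tertiary C7 nor C8 should epimerise under these conditions.

Compound list
1 | 3,3-diethoxyprop-1-yne | C#CC(OCC)OCC | starting material
2 | acetaldehyde | CC=O | starting material
3 | (3,3-diethoxyprop-1-yn-1-yl)lithium | [Li]C#CC(OCC)OCC | intermediate
4 | 5,5-diethoxypent-3-yn-2-ol (racemic) | CC(O)C#CC(OCC)OCC | intermediate
5 | 3-ethoxy-2-methylfuran | CCOc1ccoc1C | intermediate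
6 | (4-ethoxy-5-methylfuran-2-yl)lithium | [Li]c1cc(OCC)c(C)o1 | intermediate
7 | 3-ethoxy-5-iodo-2-methylfuran | CCOc1cc(I)oc1C | intermediate
8 | 5-(3,3-diethoxyprop-1-yn-1-yl)-3-ethoxy-2-methylfuran | CCOc1cc(C#CC(OCC)OCC)oc1C | intermediate
9 | orsellinic acid (2,4-dihydroxy-6-methylbenzoic acid) | Cc1cc(O)cc(O)c1C(=O)O | starting material
10 | methoxymethyl 2,4-bis(methoxymethoxy)-6-methylbenzoate | COCOC(=O)c1c(C)cc(OCOC)cc1OCOC | intermediate
11 | 2,4-bis(methoxymethoxy)-6-methylbenzoic acid | Cc1cc(OCOC)cc(OCOC)c1C(=O)O | intermediate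
12 | 1,1,3,3-tetramethoxypropane | COC(CC(OC)OC)OC | starting material
13 | malondialdehyde (propanedial) | O=CCC=O | intermediate
14 | sodium (E)-3-oxoprop-1-en-1-olate | [Na+].[O-]/C=C/C=O | intermediate
15 | 2,4-bis(methoxymethoxy)-6-methylbenzoyl chloride | Cc1cc(OCOC)cc(OCOC)c1C(Cl)=O | intermediate
16 | (E)-3-oxoprop-1-en-1-yl 2,4-bis(methoxymethoxy)-6-methylbenzoate | O=C/C=C/OC(=O)c1c(C)cc(OCOC)cc1OCOC | intermediate
17 | (1R,2R,3R,4R)-4-(3,3-diethoxyprop-1-yn-1-yl)-6-ethoxy-3-formyl-1-methyl-7-oxabicyclo[2.2.1]hept-5-en-2-yl 2,4-bis(methoxymethoxy)-6-methylbenzoate (aldehyde endo, ester exo) | C[C@]12O[C@](C#CC(OCC)OCC)(C=C1OCC)[C@H](C=O)[C@H]2OC(=O)c1c(C)cc(OCOC)cc1OCOC | intermediate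
18 | (1R,6R)-3-(3,3-diethoxyprop-1-yn-1-yl)-5-ethoxy-2-formyl-6-hydroxy-6-methylcyclohexa-2,4-dien-1-yl 2,4-bis(methoxymethoxy)-6-methylbenzoate | Cc1cc(OCOC)cc(OCOC)c1C(=O)O[C@@H]1C(C=O)=C(C#CC(OCC)OCC)C=C(OCC)[C@]1(C)O | intermediate
19 | (7R,8R)-3-(diethoxymethyl)-7-hydroxy-7-methyl-6-oxo-7,8-dihydro-6H-isochromen-8-yl 2,4-bis(methoxymethoxy)-6-methylbenzoate | Cc1cc(OCOC)cc(OCOC)c1C(=O)O[C@@H]1C2=COC(C(OCC)OCC)=CC2=CC(=O)[C@]1(C)O | intermediate
20 | (7R,8R)-3-formyl-7-hydroxy-7-methyl-6-oxo-7,8-dihydro-6H-isochromen-8-yl 2,4-dihydroxy-6-methylbenzoate | Cc1cc(O)cc(O)c1C(=O)O[C@@H]1C2=COC(C=O)=CC2=CC(=O)[C@]1(C)O | intermediate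
21 | tert-butyl 2-(triphenyl-λ5-phosphanylidene)acetate | CC(C)(C)OC(=O)C=P(c1ccccc1)(c1ccccc1)c1ccccc1 | starting material
22 | tert-butyl (E)-3-[(7R,8R)-8-(2,4-dihydroxy-6-methylbenzoyl)oxy-7-hydroxy-7-methyl-6-oxo-7,8-dihydro-6H-isochromen-3-yl]prop-2-enoate | Cc1cc(O)cc(O)c1C(=O)O[C@@H]1C2=COC(/C=C/C(=O)OC(C)(C)C)=CC2=CC(=O)[C@]1(C)O | intermediate
23 | (E)-3-[(7R,8R)-8-(2,4-dihydroxy-6-methylbenzoyl)oxy-7-hydroxy-7-methyl-6-oxo-7,8-dihydro-6H-isochromen-3-yl]prop-2-enoic acid | Cc1cc(O)cc(O)c1C(=O)O[C@@H]1C2=COC(/C=C/C(=O)O)=CC2=CC(=O)[C@]1(C)O | target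

Total step count: 14 (three branches that meet in step 9).
Longest linear sequence: 10 steps (steps 1, 2, 3, 4, 9, 10, 11, 12, 13, 14).

Steps most likely to fail

Step 9. Facial selectivity may be poor because an α-unsubstituted enal can react through either rotamer, and the cationic boron acid may degrade the alkoxyfuran or ionise its propargylic acetal before cycloaddition. If only the sense is wrong, the (S)-oxazaborolidine is substituted. The fallback sets out from 8 and 16: the cycloaddition is run without the chiral acid (in CH2Cl2 at rt, or with ZnCl2 at −40 °C), which alkoxyfurans are known to tolerate and which should give racemic cycloadduct. The enantiomers are then separated by preparative chromatography on a chiral stationary phase. The wanted antipode re-enters the route at 17 and the mirror-image cycloadduct ent-17 F1 is set aside.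

Step 10. The enolate formed at C8a may expel the exo carboxylate on C8 (towards a 7-oxanorbornadiene) in competition with the bridging oxygen, and the opened dienol may lose water and aromatise. The fallback sets out from 17 and opens the bridge without forming an enolate: TMSOTf and 2,6-lutidine in CH2Cl2 at −78 °C ionise the C4a–O bond of the vinylogous ketal, the base removes H-8a, and the C7 oxygen is held as the trimethylsilyl ether of the dienal F2 (silyl-triflate opening of oxanorbornane bridges is known chemistry). F2 is taken directly into the conditions of step 11, where the tertiary silyl ether is hydrolysed, and the route is rejoined at 19.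

Step 11. The carbonyl oxygen may close on the near alkyne carbon C4 (five-membered, furan-type ring) because the acetal withdraws electron density from C3, and the Lewis acid may ionise the C8 ester of 18. The fallback sets out from 7 and carries the formyl carbon as a silyloxymethyl group, which biases C3 less and needs no strong-acid unmasking of an acetal. Sonogashira coupling of 7 with tert-butyldimethyl(prop-2-yn-1-yloxy)silane gives the silyloxypropynyl furan F3. Under the conditions of steps 9, 10 and 11 this gives the cycloadduct F4, the dienal F5 and the silyloxymethyl pyran F6. TFA/H2O then removes the silyl and MOM groups to give the hydroxymethyl pyran F7, and MnO2 in CH2Cl2 oxidises this allylic-type alcohol to the aldehyde, rejoining the route at 20.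

Further compounds
F1 | step 9 | ent-17, (1S,2S,3S,4S)-4-(3,3-diethoxyprop-1-yn-1-yl)-6-ethoxy-3-formyl-1-methyl-7-oxabicyclo[2.2.1]hept-5-en-2-yl 2,4-bis(methoxymethoxy)-6-methylbenzoate | C[C@@]12O[C@@](C#CC(OCC)OCC)(C=C1OCC)[C@@H](C=O)[C@@H]2OC(=O)c1c(C)cc(OCOC)cc1OCOC
F2 | step 10 | C7 trimethylsilyl ether of 18 | Cc1cc(OCOC)cc(OCOC)c1C(=O)O[C@@H]1C(C=O)=C(C#CC(OCC)OCC)C=C(OCC)[C@]1(C)O[Si](C)(C)C
F3 | step 11 | tert-butyl{[3-(4-ethoxy-5-methylfuran-2-yl)prop-2-yn-1-yl]oxy}dimethylsilane | CCOc1cc(C#CCO[Si](C)(C)C(C)(C)C)oc1C
F4 | step 11 | silyloxymethyl analogue of cycloadduct 17 (same configuration, aldehyde endo, ester exo) | C[C@]12O[C@](C#CCO[Si](C)(C)C(C)(C)C)(C=C1OCC)[C@H](C=O)[C@H]2OC(=O)c1c(C)cc(OCOC)cc1OCOC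
F5 | step 11 | silyloxymethyl analogue of dienal 18 (same configuration) | Cc1cc(OCOC)cc(OCOC)c1C(=O)O[C@@H]1C(C=O)=C(C#CCO[Si](C)(C)C(C)(C)C)C=C(OCC)[C@]1(C)O
F6 | step 11 | (7R,8R)-3-[(tert-butyldimethylsilyl)oxymethyl]-7-hydroxy-7-methyl-6-oxo-7,8-dihydro-6H-isochromen-8-yl 2,4-bis(methoxymethoxy)-6-methylbenzoate | Cc1cc(OCOC)cc(OCOC)c1C(=O)O[C@@H]1C2=COC(CO[Si](C)(C)C(C)(C)C)=CC2=CC(=O)[C@]1(C)O
F7 | step 11 | (7R,8R)-7-hydroxy-3-(hydroxymethyl)-7-methyl-6-oxo-7,8-dihydro-6H-isochromen-8-yl 2,4-dihydroxy-6-methylbenzoate | Cc1cc(O)cc(O)c1C(=O)O[C@@H]1C2=COC(CO)=CC2=CC(=O)[C@]1(C)O
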